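**Retrosynthetic overview**

- The cyclohexene is the head-to-head [4+2] dimer of one achiral diene, 3-(2-methylbut-3-en-2-yl)-5-[(E)-3-methylbuta-1,3-dienyl]indole. Cutting ring bonds C1–C6 and C4–C5 gives one molecule as the 4π unit (ArCH=CH–C(Me)=CH2) and the isopropenyl C=C of a second as the 2π unit.
- Both stereocentres are set in that dimerisation, run as a chiral-phosphate-templated, photoredox hole-catalysed Diels–Alder reaction.
- The monomer is cut at indole C5 (Suzuki) into 5-bromo-3-(2-methylbut-3-en-2-yl)indole and an (E)-dienyl pinacol boronate made from 2-methylbut-1-en-3-yne.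
- The bromoindole is cut (Fischer) into (4-bromophenyl)hydrazine and 3,3-dimethylpent-4-enal, the latter from its cheap methyl ester.
- Ring order: indole pyrrole ring first, cyclohexene ring last; no protecting groups.

Assumption: cyclohexene locants are C1 = ring CH bearing the indol-5-yl, C2=C3 = ring alkene, C6 = quaternary carbon. The target is (1R,6S), with the aryl at C1 trans to the ethenyl arm at C6 and cis to the C6 methyl. The sense of induction of the phosphate in step 5 cannot be predicted with certainty; both enantiomers are equally available, and the one that gives the (1R,6S) series is chosen by trial.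

**Step 1**
Reactants: 1 methyl 3,3-dimethylpent-4-enoate
Product: 2 3,3-dimethylpent-4-enal
Conditions: DIBAL-H (1.05 equiv), CH2Cl2, −78 °C; MeOH then aq. Rochelle salt; careful distillation
Reagents that add atoms: none
Why: Low-temperature DIBAL-H partial reduction of a methyl ester stops at the aldehyde oxidation level until aqueous work-up, and the isolated vinyl group is inert to the hydride.

**Step 2**
Reactants: 2 3,3-dimethylpent-4-enal; 3 (4-bromophenyl)hydrazine hydrochloride
Product: 5 5-bromo-3-(2-methylbut-3-en-2-yl)-1H-indole, via hydrazone 4 (not isolated)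
Conditions: AcOH, 25 °C, 1 h, then 80 °C, 3 h
Reagents that add atoms: none
Why: Fischer indole synthesis via hydrazone 4: the only enolisable position is the CH2 next to the quaternary carbon, so the [3,3]-sigmatropic step places the 2-methylbut-3-en-2-yl group at C3 (as in the known preparation of 3-tert-butylindole) and the para-bromine can only end up at C5; no stereocentre is formed.

**Step 3**
Reactants: 6 2-methylbut-1-en-3-yne
Product: 7 4,4,5,5-tetramethyl-2-[(1E)-3-methylbuta-1,3-dien-1-yl]-1,3,2-dioxaborolane
Conditions: HBpin (1.05 equiv), Cp2Zr(H)Cl (5 mol%), Et3N (10 mol%), neat, sealed tube, 60 °C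
Reagents that add atoms: pinacolborane, [H]B1OC(C)(C)C(C)(C)O1
Why: Zirconium-catalysed hydroboration of a terminal alkyne is a syn, anti-Markovnikov addition, so it gives only the (E)-alkenyl boronate and leaves the 1,1-disubstituted alkene untouched.

**Step 4**
Reactants: 5 5-bromo-3-(2-methylbut-3-en-2-yl)-1H-indole; 7 4,4,5,5-tetramethyl-2-[(1E)-3-methylbuta-1,3-dien-1-yl]-1,3,2-dioxaborolane
Product: 8 3-(2-methylbut-3-en-2-yl)-5-[(1E)-3-methylbuta-1,3-dien-1-yl]-1H-indole
Conditions: Pd(OAc)2 (3 mol%), SPhos (6 mol%), K3PO4, THF/H2O 10:1, 40 °C, BHT (trace); stored cold in solution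
Reagents that add atoms: none
Why: Suzuki–Miyaura coupling tolerates the free indole N–H and transfers the alkenyl group with retention of the (E)-geometry, and 40 °C keeps the diene from dimerising thermally.

**Step 5**
Reactants: 8 3-(2-methylbut-3-en-2-yl)-5-[(1E)-3-methylbuta-1,3-dien-1-yl]-1H-indole (two molecules)
Product: 10 5-[(1R,6S)-3,6-dimethyl-6-{(E)-2-[3-(2-methylbut-3-en-2-yl)-1H-indol-5-yl]ethenyl}cyclohex-2-en-1-yl]-3-(2-methylbut-3-en-2-yl)-1H-indole, via distonic bis-allylic radical cation 9 (not isolated)
Conditions: [Ir(ppy)2(dtbbpy)]PF6 (2 mol%), tetrabutylammonium 3,3'-bis(2,4,6-triisopropylphenyl)-1,1'-binaphthyl-2,2'-diyl phosphate (10 mol%, whichever enantiomer leads to the (1R,6S) product), CH2Cl2 (0.05 M), 450 nm LEDs, −40 °C, Ar; stopped at about 70% conversion, 8 recycled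
Reagents that add atoms: none
Why: Proposed new method: the chiral phosphate hydrogen-bonds the N–H of one molecule of 8 so that only this complex is oxidised by the weakly oxidising excited Ir(III) catalyst (proton-coupled electron transfer, no racemic background from free 8), the phosphate-bound radical cation (spin delocalised from N1 through C5 to the terminal CH2) bonds CH2-to-CH2 to a second 8 held by its N–H on the other phosphate oxygen to give 9, and 9 can reach a six-membered ring only by joining the tertiary allylic carbon of one half to the benzylic carbon of the other, which is the natural head-to-head constitution; one phosphate can clamp both N–H groups only when the two indoles lie slipped-parallel, that is with the styryl arm exo and the methyl endo, which sets the C1-aryl/C6-ethenyl trans relationship, while the 3,3'-aryl walls of the chosen phosphate enantiomer select one helical sense of this stack and hence the (1R,6S) enantiomer, and electron return from Ir(II) or from fresh, more easily oxidised 8 releases 10; the closest known reaction types are the visible-light radical-cation (hole-catalysed) Diels–Alder reaction of electron-rich styrenes and dienes and the chiral-phosphate-controlled reactions of hydrogen-bonded indole radical cations.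

**Compound list**

1 | methyl 3,3-dimethylpent-4-enoate | COC(=O)CC(C)(C)C=C | starting material
2 | 3,3-dimethylpent-4-enal | O=CCC(C)(C)C=C | intermediate
3 | (4-bromophenyl)hydrazine hydrochloride | NNc1ccc(Br)cc1.Cl | starting material
4 | (E)-1-(4-bromophenyl)-2-(3,3-dimethylpent-4-en-1-ylidene)hydrazine | C=CC(C)(C)C/C=N/Nc1ccc(Br)cc1 | intermediate (not isolated)
5 | 5-bromo-3-(2-methylbut-3-en-2-yl)-1H-indole | C=CC(C)(C)c1c[nH]c2ccc(Br)cc12 | intermediate
6 | 2-methylbut-1-en-3-yne | C=C(C)C#C | starting material
7 | 4,4,5,5-tetramethyl-2-[(1E)-3-methylbuta-1,3-dien-1-yl]-1,3,2-dioxaborolane | C=C(C)/C=C/B1OC(C)(C)C(C)(C)O1 | intermediate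
8 | 3-(2-methylbut-3-en-2-yl)-5-[(1E)-3-methylbuta-1,3-dien-1-yl]-1H-indole | C=CC(C)(C)c1c[nH]c2ccc(/C=C/C(C)=C)cc12 | intermediate
9 | (1E,7E)-3,6-dimethyl-1,8-bis[3-(2-methylbut-3-en-2-yl)-1H-indol-5-yl]octa-1,7-diene-3,6-diyl radical cation (one resonance form drawn) | C=CC(C)(C)c1c[nH]c2ccc(/C=C/[C](C)CC[C+](C)/C=C/c3ccc4[nH]cc(C(C)(C)C=C)c4c3)cc12 | intermediate (not isolated)
10 | 5-[(1R,6S)-3,6-dimethyl-6-{(E)-2-[3-(2-methylbut-3-en-2-yl)-1H-indol-5-yl]ethenyl}cyclohex-2-en-1-yl]-3-(2-methylbut-3-en-2-yl)-1H-indole | C=CC(C)(C)c1c[nH]c2ccc(/C=C/[C@]3(C)CCC(C)=C[C@H]3c3ccc4[nH]cc(C(C)(C)C=C)c4c3)cc12 | target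

**Totals**

Total steps: 5. Longest linear sequence: 4 (steps 1, 2, 4, 5); step 3 is a one-step side branch.

**Steps most likely to fail, with fallbacks**

Step 5 is the main risk. The diastereo- and enantioselectivity rest on an untested template model, and [2+2] adducts, the cis diastereomer or oligomers may compete. The fallback sets out from 8 and comes back at 10. Compound 8 is dimerised without any catalyst in a purely thermal Diels–Alder reaction (2 M in toluene, BHT, 120 °C, sealed tube, dark). This gives the trans dimer as a racemate, that is 10 together with the (1S,6R)-enantiomer of 10 F1. The racemate is purified on silica, and 10 is separated from F1 by preparative SFC on an amylose tris(3,5-dimethylphenylcarbamate) stationary phase.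

Step 2 is the second risk. The acid may shift or hydrate the 2-methylbut-3-en-2-yl group, and aldehyde-derived Fischer reactions can be low-yielding. The fallback sets out from 2 and comes back at 5. Compound 2 is condensed with commercial 4-bromo-2-iodoaniline to (E)-N-(4-bromo-2-iodophenyl)-3,3-dimethylpent-4-en-1-imine F2. In the same flask its enamine tautomer undergoes an intramolecular Heck cyclisation at the C–I bond (Pd(OAc)2, DABCO, DMF, 85 °C), a non-acidic palladium-catalysed indole annulation that leaves the C–Br bond for step 4.

Step 4 is the third risk. The dienyl boronate can protodeboronate or polymerise, and the product diene can dimerise during coupling. The fallback sets out from 5 and comes back at 8. Compound 5 undergoes a Heck reaction with 2-methylbut-3-en-2-ol in fivefold excess (Pd(OAc)2, P(o-tol)3, Et3N, MeCN, 90 °C) to give (E)-2-methyl-4-[3-(2-methylbut-3-en-2-yl)-1H-indol-5-yl]but-3-en-2-ol F3. This stable tertiary allylic alcohol is dehydrated with Burgess reagent (THF, 25 to 50 °C) to 8 just before the dimerisation.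

**Further compounds**

F1 | step 5 | (1S,6R)-enantiomer of 10 | C=CC(C)(C)c1c[nH]c2ccc(/C=C/[C@@]3(C)CCC(C)=C[C@@H]3c3ccc4[nH]cc(C(C)(C)C=C)c4c3)cc12
F2 | step 2 | (E)-N-(4-bromo-2-iodophenyl)-3,3-dimethylpent-4-en-1-imine | C=CC(C)(C)C/C=N/c1ccc(Br)cc1I
F3 | step 4 | (E)-2-methyl-4-[3-(2-methylbut-3-en-2-yl)-1H-indol-5-yl]but-3-en-2-ol | C=CC(C)(C)c1c[nH]c2ccc(/C=C/C(C)(C)O)cc12
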